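**Plan** (acid part numbered as 1,2,3,4,4a,7,8,8a-octahydronaphthalene, C-1 = CH–CO2R)
Retrosynthesis: cut the glyceride (ester O–CH2, then epoxide C–O), the C-5–side-chain bond (sp2–sp3 coupling), ring B at C-6=C-7 and C-4a–C-5 (aldol condensation, aldol); add a C-4 ketone and a C-3–C-7 bond as helpers; last, cut C-2–C-3 together with C-1–C-8a.
Enabling feature: in ring A (C-1, C-2, C-3, C-4, C-4a, C-8a) the CH2 C-4 lies next to quaternary C-4a. With C-4 as a ketone, C-3=C-4(O)–C-4a=C-8a is the cross-conjugated dienolate of a 2,3-dimethylcyclohexenone and C-2/C-1 is a crotonate. The temporary ring C-3, C-4, C-4a, C-8a, C-8, C-7 (3-methylcarvone) holds that diene s-cis with the C-8a methyl pointing outward.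
Forward: ring A forms first inside a bicyclo[2.2.2]octanone; C-4a is acetylated; the carvone ring is opened between C-3 and C-7 (retro-aldol) and ring B is closed (aldol condensation); the side chain comes by Negishi coupling; C-4 is deoxygenated; the glyceride is made last.
Stereochemistry: the carvone stereocentre (later C-7, then destroyed) sends the crotonate to the opposite face and so fixes C-8a, C-1 and C-2 in one event; C-4a follows by attack anti to the endo ester, which forces the cis ring fusion; the glycerol centre is bought as (S)-glycidyl nosylate.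

Key step: step 3

Remark: 2, 7 and 8 are each expected as epimers at one carbon (C-1 of 2, C-6 of 7, the carbinol carbon of 8) that is planarised in the following step, so the epimers converge; one epimer of 7 is drawn.

**Step 1**
Reactants: 1 (R)-(−)-carvone
Product: 2 (5R)-1,2-dimethyl-5-(prop-1-en-2-yl)cyclohex-2-en-1-ol
Conditions: CH3Li, Et2O, −78 °C; then H2O
Reagents that add atoms: methyllithium, C[Li]
Why: 1,2-addition of the organolithium to the enone carbonyl should give the tertiary allylic alcohol needed for the transposition, without touching the ring stereocentre.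

**Step 2**
Reactants: 2 (5R)-1,2-dimethyl-5-(prop-1-en-2-yl)cyclohex-2-en-1-ol
Product: 3 (5S)-2,3-dimethyl-5-(prop-1-en-2-yl)cyclohex-2-en-1-one
Conditions: [C5H5NH][CrO3Cl] (pyridinium chlorochromate), CH2Cl2, rt
Reagents that add atoms: pyridinium chlorochromate, [O-][Cr](=O)(=O)Cl.c1cc[nH+]cc1
Why: Babler–Dauben oxidative 1,3-transposition (chromate ester, [3,3] shift, oxidation) should move the oxygen to the former C-3 and leave the β-methyl enone; the stereocentre keeps its arrangement and changes descriptor only through the sequence rules.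

**Step 3**
Reactants: 3 (5S)-2,3-dimethyl-5-(prop-1-en-2-yl)cyclohex-2-en-1-one, 4 methyl (2E)-but-2-enoate
Product: 7 methyl (1S,2S,3R,4R,6S,8S)-1,3,6-trimethyl-5-oxo-8-(prop-1-en-2-yl)bicyclo[2.2.2]octane-2-carboxylate, via lithium dienolate 5 (not isolated), via ester enolate 6 (not isolated)
Conditions: LiN(iPr)2, THF, −78 °C; then 4, −78 °C → rt; aq NH4Cl
Reagents that add atoms: none
Why: LiN(iPr)2 removes a C-6 hydrogen of 3 under kinetic control to give the cross-conjugated dienolate 5, whose C-6 adds to the β-carbon of 4 (first new bond) to give ester enolate 6, and the α-carbon of 6 then adds to the methyl-bearing β-carbon (C-3) of the regenerated enone (second new bond, quaternary centre). This is the double Michael (anionic [4+2]) annulation of cyclohexenone kinetic dienolates with acrylates and crotonates, a reaction type well established on carvone-type enones. The second addition closes the bicyclo[2.2.2]octane, that is both new six-membered rings at once, in a 6-endo-trig Michael mode, the carvone ring holding the four dienolate carbons s-cis. The crotonate is taken up on the ring face anti to the isopropenyl group, which sits next to the first bond-forming site, and this fixes both bridgeheads (C-1 and C-4 of 7); at C-2 the ester turns endo, syn to the enolate bridge, through lithium chelation between ester enolate and enone oxygen, and at C-3 the methyl ends trans to the ester because the E geometry of 4 is carried through this closed, Diels–Alder-like pathway; C-6 is set only on protonation and is planarised again in step 4. The step needs α'- over γ-deprotonation (LiN(iPr)2 at −78 °C), face selectivity (isopropenyl group) and endo selectivity (chelation, and the C-3 methyl of the ring-held diene pointing outward), and together these place the ester cis and the new methyl trans to the quaternary methyl, as in the target.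

**Step 4**
Reactants: 7 methyl (1S,2S,3R,4R,6S,8S)-1,3,6-trimethyl-5-oxo-8-(prop-1-en-2-yl)bicyclo[2.2.2]octane-2-carboxylate
Product: 8 methyl (1R,2S,3R,4R,6S,8S)-6-(1-hydroxyethyl)-1,3,6-trimethyl-5-oxo-8-(prop-1-en-2-yl)bicyclo[2.2.2]octane-2-carboxylate
Conditions: LiN(iPr)2, THF, −78 → 0 °C; CH3CHO, −78 °C; AcOH, −78 °C
Reagents that add atoms: acetaldehyde, CC=O
Why: aldol addition of the only possible ketone enolate (the other α-carbon is a bridgehead, Bredt's rule), the aldehyde entering anti to the endo ester, that is from the face of the CH2–CH(isopropenyl) bridge, should set the second quaternary centre with the new carbon syn to that bridge.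

**Step 5**
Reactants: 8 methyl (1R,2S,3R,4R,6S,8S)-6-(1-hydroxyethyl)-1,3,6-trimethyl-5-oxo-8-(prop-1-en-2-yl)bicyclo[2.2.2]octane-2-carboxylate
Product: 9 methyl (1R,2S,3R,4R,6S,8S)-6-acetyl-1,3,6-trimethyl-5-oxo-8-(prop-1-en-2-yl)bicyclo[2.2.2]octane-2-carboxylate
Conditions: Dess–Martin periodinane, CH2Cl2, rt
Reagents that add atoms: none
Why: Dess–Martin oxidation of the secondary alcohol under neutral conditions should give the β-diketone without retro-aldol loss of the new two-carbon unit.

**Step 6**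
Reactants: 9 methyl (1R,2S,3R,4R,6S,8S)-6-acetyl-1,3,6-trimethyl-5-oxo-8-(prop-1-en-2-yl)bicyclo[2.2.2]octane-2-carboxylate
Product: 10 methyl (1R,2S,3R,4R,6S,8S)-6-acetyl-8-(acetyloxy)-1,3,6-trimethyl-5-oxobicyclo[2.2.2]octane-2-carboxylate
Conditions: O3, CH2Cl2/MeOH, −78 °C; then Ac2O, Et3N, DMAP (cat.), CH2Cl2, 0 °C → rt
Reagents that add atoms: ozone, [O-][O+]=O; methanol, CO
Why: ozonolysis in methanol gives the α-methoxy hydroperoxide, whose peracetate undergoes Criegee rearrangement with migration of the ring carbon to oxygen with retention, turning the isopropenyl group into an acetate (it cannot eliminate, since the α-carbon is a bridgehead).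

**Step 7**
Reactants: 10 methyl (1R,2S,3R,4R,6S,8S)-6-acetyl-8-(acetyloxy)-1,3,6-trimethyl-5-oxobicyclo[2.2.2]octane-2-carboxylate
Product: 13 methyl (1S,2R,4aR,8aR)-2,4a,8a-trimethyl-4,5-dioxo-1,2,3,4,4a,5,8,8a-octahydronaphthalene-1-carboxylate, via ketol 11 (not isolated), via keto aldehyde 12 (not isolated)
Conditions: TsOH·H2O, MeOH, 50 °C; then toluene, 80 °C
Reagents that add atoms: none
Why: acid methanolysis frees β-hydroxy ketone 11, strain-driven retro-aldol cleavage between the bridgehead α-carbon and the carbinol carbon opens the carvone ring to 12, and intramolecular aldol condensation of the acetyl methyl with the aldehyde (the only productive pairing, the others giving four-membered rings or a bridgehead alkene) closes ring B cis-fused, acid being chosen because alkoxide would cleave the β-diketone by retro-Claisen reaction.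

**Step 8**
Reactants: 13 methyl (1S,2R,4aR,8aR)-2,4a,8a-trimethyl-4,5-dioxo-1,2,3,4,4a,5,8,8a-octahydronaphthalene-1-carboxylate
Product: 15 methyl (1S,2R,4aS,8aR)-2,4a,8a-trimethyl-4-oxo-5-{[(trifluoromethyl)sulfonyl]oxy}-1,2,3,4,4a,7,8,8a-octahydronaphthalene-1-carboxylate, via silyl enol ether 14 (not isolated)
Conditions: [(Ph3P)CuH]6 (cat.), PhMe2SiH, toluene, rt; then CsF, PhN(SO2CF3)2, DME, rt
Reagents that add atoms: N-phenylbis(trifluoromethanesulfonimide), O=S(=O)(N(c1ccccc1)S(=O)(=O)C(F)(F)F)C(F)(F)F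
Why: copper hydride 1,4-hydrosilylation reduces only the conjugated ketone and gives the C-5 silyl enol ether 14 regiospecifically, and fluoride-triggered O-sulfonylation of 14 turns it into the enol triflate with the C-5=C-6 double bond fixed, the isolated C-4 ketone and the ester being left alone.

**Step 9**
Reactants: 15 methyl (1S,2R,4aS,8aR)-2,4a,8a-trimethyl-4-oxo-5-{[(trifluoromethyl)sulfonyl]oxy}-1,2,3,4,4a,7,8,8a-octahydronaphthalene-1-carboxylate, 16 5-bromo-2-methylpent-2-ene
Product: 17 methyl (1S,2R,4aR,8aR)-2,4a,8a-trimethyl-5-(4-methylpent-3-en-1-yl)-4-oxo-1,2,3,4,4a,7,8,8a-octahydronaphthalene-1-carboxylate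
Conditions: 16, Zn, LiCl, THF, 40 °C; then 15, Pd(dppf)Cl2 (5 mol %), THF, 50 °C
Reagents that add atoms: none
Why: Negishi sp2–sp3 coupling of the alkenyl triflate with the primary alkylzinc bromide installs the side chain at C-5, and ketone, ester and the trisubstituted alkene are tolerated.

**Step 10**
Reactants: 17 methyl (1S,2R,4aR,8aR)-2,4a,8a-trimethyl-5-(4-methylpent-3-en-1-yl)-4-oxo-1,2,3,4,4a,7,8,8a-octahydronaphthalene-1-carboxylate
Product: 18 (1S,2R,4aR,8aR)-2,4a,8a-trimethyl-5-(4-methylpent-3-en-1-yl)-1,2,3,4,4a,7,8,8a-octahydronaphthalene-1-carboxylic acid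
Conditions: N2H4·H2O, KOH, diethylene glycol, 130 °C, then 200 °C; then aq HCl
Reagents that add atoms: potassium hydroxide, [K+].[OH-]
Why: Wolff–Kishner reduction (Huang-Minlon procedure) removes the C-4 carbonyl helper, now the only ketone and unable to conjugate with the C-5 alkene because C-4a is quaternary, while the hot alkali saponifies the hindered methyl ester in the same operation and leaves C-1 in its equatorial configuration trans to the C-2 methyl.

**Step 11**
Reactants: 18 (1S,2R,4aR,8aR)-2,4a,8a-trimethyl-5-(4-methylpent-3-en-1-yl)-1,2,3,4,4a,7,8,8a-octahydronaphthalene-1-carboxylic acid, 19 (2S)-oxiran-2-ylmethyl 3-nitrobenzenesulfonate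
Product: 20 (2S)-oxiran-2-ylmethyl (1S,2R,4aR,8aR)-2,4a,8a-trimethyl-5-(4-methylpent-3-en-1-yl)-1,2,3,4,4a,7,8,8a-octahydronaphthalene-1-carboxylate
Conditions: Cs2CO3, DMF, rt
Reagents that add atoms: none
Why: SN2 O-alkylation of the cesium carboxylate at the sulfonate-bearing CH2 (insensitive to the hindrance of the acid, the nosylate leaving faster than the epoxide opens) should give the glycidyl ester with the stereocentre untouched.

**Step 12**
Reactants: 20 (2S)-oxiran-2-ylmethyl (1S,2R,4aR,8aR)-2,4a,8a-trimethyl-5-(4-methylpent-3-en-1-yl)-1,2,3,4,4a,7,8,8a-octahydronaphthalene-1-carboxylate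
Product: 21 (2S)-3-(acetyloxy)-2-hydroxypropyl (1S,2R,4aR,8aR)-2,4a,8a-trimethyl-5-(4-methylpent-3-en-1-yl)-1,2,3,4,4a,7,8,8a-octahydronaphthalene-1-carboxylate
Conditions: AcOH (5 equiv), Bu4N(OAc) (cat.), toluene, 60 °C
Reagents that add atoms: acetic acid, CC(O)=O
Why: acetate-catalysed SN2 opening of the terminal epoxide at its CH2 by acetic acid, the standard route from glycidyl esters to 1,3-diacylglycerols, leaves the carbinol stereocentre unchanged and gives the 1,3-diester, which is also the more stable acyl isomer.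

**Compound list**
1 | (R)-(−)-carvone, (5R)-2-methyl-5-(prop-1-en-2-yl)cyclohex-2-en-1-one | CC(=C)[C@@H]1CC=C(C)C(=O)C1 | starting material
2 | (5R)-1,2-dimethyl-5-(prop-1-en-2-yl)cyclohex-2-en-1-ol, both C-1 epimers | CC(=C)[C@@H]1CC=C(C)C(C)(O)C1 | intermediate
3 | (5S)-2,3-dimethyl-5-(prop-1-en-2-yl)cyclohex-2-en-1-one (3-methylcarvone) | CC(=C)[C@@H]1CC(=O)C(C)=C(C)C1 | intermediate
4 | methyl (2E)-but-2-enoate (methyl crotonate) | C/C=C/C(=O)OC | starting material
5 | lithium (3S)-5,6-dimethyl-3-(prop-1-en-2-yl)cyclohexa-1,5-dien-1-olate | CC(=C)[C@@H]1C=C(O[Li])C(C)=C(C)C1 | intermediate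
6 | lithium ester enolate of methyl 3-[3,4-dimethyl-2-oxo-6-(prop-1-en-2-yl)cyclohex-3-en-1-yl]butanoate (Michael adduct, side chain trans to isopropenyl) | CO/C(O[Li])=C/[C@H](C)[C@H]1C(=O)C(C)=C(C)C[C@@H]1C(C)=C | intermediate
7 | methyl (1S,2S,3R,4R,6S,8S)-1,3,6-trimethyl-5-oxo-8-(prop-1-en-2-yl)bicyclo[2.2.2]octane-2-carboxylate (ester syn to the ketone bridge, 3-methyl anti to it, isopropenyl syn to it; C-6 epimer drawn as from protonation anti to the ester) | COC(=O)[C@H]1[C@H](C)[C@H]2C(=O)[C@@H](C)[C@]1(C)C[C@@H]2C(C)=C | intermediate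
8 | methyl (1R,2S,3R,4R,6S,8S)-6-(1-hydroxyethyl)-1,3,6-trimethyl-5-oxo-8-(prop-1-en-2-yl)bicyclo[2.2.2]octane-2-carboxylate, both carbinol epimers | COC(=O)[C@H]1[C@H](C)[C@H]2C(=O)[C@@](C(C)O)(C)[C@]1(C)C[C@@H]2C(C)=C | intermediate
9 | methyl (1R,2S,3R,4R,6S,8S)-6-acetyl-1,3,6-trimethyl-5-oxo-8-(prop-1-en-2-yl)bicyclo[2.2.2]octane-2-carboxylate | COC(=O)[C@H]1[C@H](C)[C@H]2C(=O)[C@@](C(C)=O)(C)[C@]1(C)C[C@@H]2C(C)=C | intermediate
10 | methyl (1R,2S,3R,4R,6S,8S)-6-acetyl-8-(acetyloxy)-1,3,6-trimethyl-5-oxobicyclo[2.2.2]octane-2-carboxylate | COC(=O)[C@H]1[C@H](C)[C@H]2C(=O)[C@@](C(C)=O)(C)[C@]1(C)C[C@@H]2OC(C)=O | intermediate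
11 | methyl (1R,2S,3R,4R,6S,8S)-6-acetyl-8-hydroxy-1,3,6-trimethyl-5-oxobicyclo[2.2.2]octane-2-carboxylate | COC(=O)[C@H]1[C@H](C)[C@H]2C(=O)[C@@](C(C)=O)(C)[C@]1(C)C[C@@H]2O | intermediate
12 | methyl (1S,2R,5S,6R)-5-acetyl-2,5,6-trimethyl-4-oxo-6-(2-oxoethyl)cyclohexane-1-carboxylate | COC(=O)[C@H]1[C@H](C)CC(=O)[C@@](C(C)=O)(C)[C@]1(C)CC=O | intermediate
13 | methyl (1S,2R,4aR,8aR)-2,4a,8a-trimethyl-4,5-dioxo-1,2,3,4,4a,5,8,8a-octahydronaphthalene-1-carboxylate | COC(=O)[C@H]1[C@H](C)CC(=O)[C@]2(C)C(=O)C=CC[C@]12C | intermediate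
14 | methyl (1S,2R,4aS,8aR)-5-{[dimethyl(phenyl)silyl]oxy}-2,4a,8a-trimethyl-4-oxo-1,2,3,4,4a,7,8,8a-octahydronaphthalene-1-carboxylate | COC(=O)[C@H]1[C@H](C)CC(=O)[C@]2(C)C(O[Si](C)(C)c3ccccc3)=CCC[C@]12C | intermediate
15 | methyl (1S,2R,4aS,8aR)-2,4a,8a-trimethyl-4-oxo-5-{[(trifluoromethyl)sulfonyl]oxy}-1,2,3,4,4a,7,8,8a-octahydronaphthalene-1-carboxylate | COC(=O)[C@H]1[C@H](C)CC(=O)[C@]2(C)C(OS(=O)(=O)C(F)(F)F)=CCC[C@]12C | intermediate
16 | 5-bromo-2-methylpent-2-ene | CC(C)=CCCBr | starting material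
17 | methyl (1S,2R,4aR,8aR)-2,4a,8a-trimethyl-5-(4-methylpent-3-en-1-yl)-4-oxo-1,2,3,4,4a,7,8,8a-octahydronaphthalene-1-carboxylate | COC(=O)[C@H]1[C@H](C)CC(=O)[C@]2(C)C(CCC=C(C)C)=CCC[C@]12C | intermediate
18 | (1S,2R,4aR,8aR)-2,4a,8a-trimethyl-5-(4-methylpent-3-en-1-yl)-1,2,3,4,4a,7,8,8a-octahydronaphthalene-1-carboxylic acid | OC(=O)[C@H]1[C@H](C)CC[C@]2(C)C(CCC=C(C)C)=CCC[C@]12C | intermediate
19 | (2S)-oxiran-2-ylmethyl 3-nitrobenzenesulfonate, (S)-glycidyl nosylate | [O-][N+](=O)c1cccc(c1)S(=O)(=O)OC[C@@H]2CO2 | starting material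
20 | (2S)-oxiran-2-ylmethyl (1S,2R,4aR,8aR)-2,4a,8a-trimethyl-5-(4-methylpent-3-en-1-yl)-1,2,3,4,4a,7,8,8a-octahydronaphthalene-1-carboxylate | O=C(OC[C@@H]3CO3)[C@H]1[C@H](C)CC[C@]2(C)C(CCC=C(C)C)=CCC[C@]12C | intermediate
21 | (2S)-3-(acetyloxy)-2-hydroxypropyl (1S,2R,4aR,8aR)-2,4a,8a-trimethyl-5-(4-methylpent-3-en-1-yl)-1,2,3,4,4a,7,8,8a-octahydronaphthalene-1-carboxylate | CC(=O)OC[C@H](O)COC(=O)[C@H]1[C@H](C)CC[C@]2(C)C(CCC=C(C)C)=CCC[C@]12C | target

**Totals**
Total step count: 12. Longest linear sequence: 12 steps (1 to 21).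

**Steps most likely to fail**

Step 3. The hindered dienolate may transfer a proton to the crotonate instead of adding, or the sequence may stop after the first Michael addition, because the second addition must build a quaternary carbon on a β,β-disubstituted enone. Fallback by cycloaddition, setting out from 3: the kinetic enolate is trapped (LiN(iPr)2, then tBuMe2SiCl, DMPU, THF, −78 °C) as the silyl dienol ether tert-butyl{[(3S)-5,6-dimethyl-3-(prop-1-en-2-yl)cyclohexa-1,5-dien-1-yl]oxy}dimethylsilane F1. F1 is heated with 4 (toluene, 150 °C, sealed tube) in a Diels–Alder reaction, expected to proceed endo and anti to the isopropenyl group, to give the silyl enol ether adduct methyl 5-{[tert-butyl(dimethyl)silyl]oxy}-1,3,6-trimethyl-8-(prop-1-en-2-yl)bicyclo[2.2.2]oct-5-ene-2-carboxylate F2. Desilylation (Bu4NF, AcOH, THF) brings the route back at 7.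

Step 4. Enolisation at the congested tertiary α-carbon may be incomplete, and the aldol addition that creates a quaternary carbon next to a quaternary bridgehead may revert on work-up. Fallback by irreversible C-acylation, setting out from 7: KN(SiMe3)2 then Me3SiCl (THF, −78 → 0 °C) gives the silyl enol ether methyl 1,3,6-trimethyl-8-(prop-1-en-2-yl)-5-[(trimethylsilyl)oxy]bicyclo[2.2.2]oct-5-ene-2-carboxylate F3. Mukaiyama-type acylation of F3 with acetyl chloride and ZnCl2 (CH2Cl2, −78 → 0 °C), again from the face anti to the ester, gives the β-diketone directly; the route is rejoined at 9 and 8 is skipped.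

Step 7. Acid methanolysis of the hindered acetate may be slow, the β-diketone may lose its acetyl group by retro-Claisen cleavage, or the cascade may stall before dehydration. Fallback that frees the hydroxyl group without an ester cleavage, setting out from 9: ozonolysis in MeOH (−78 °C) followed by FeSO4·7H2O and TEMPO (reductive cleavage of the α-methoxy hydroperoxide, β-scission, trapping of the ring radical) gives the alkoxyamine methyl 6-acetyl-1,3,6-trimethyl-5-oxo-8-[(2,2,6,6-tetramethylpiperidin-1-yl)oxy]bicyclo[2.2.2]octane-2-carboxylate F4. N–O cleavage with Zn in AcOH gives the ketol methyl 6-acetyl-8-hydroxy-1,3,6-trimethyl-5-oxobicyclo[2.2.2]octane-2-carboxylate F5 as C-8 epimers (one of them is 11). Pyrrolidine (cat.) and AcOH in toluene at 60 °C then effect retro-aldol opening and aldol condensation, and the route is rejoined at 13.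

**Further compounds**
F1 | step 3 | tert-butyl{[(3S)-5,6-dimethyl-3-(prop-1-en-2-yl)cyclohexa-1,5-dien-1-yl]oxy}dimethylsilane | CC(=C)[C@@H]1C=C(O[Si](C)(C)C(C)(C)C)C(C)=C(C)C1
F2 | step 3 | methyl 5-{[tert-butyl(dimethyl)silyl]oxy}-1,3,6-trimethyl-8-(prop-1-en-2-yl)bicyclo[2.2.2]oct-5-ene-2-carboxylate (configuration as in 7) | COC(=O)[C@H]1[C@H](C)[C@H]2C(O[Si](C)(C)C(C)(C)C)=C(C)[C@]1(C)C[C@@H]2C(C)=C
F3 | step 4 | methyl 1,3,6-trimethyl-8-(prop-1-en-2-yl)-5-[(trimethylsilyl)oxy]bicyclo[2.2.2]oct-5-ene-2-carboxylate (configuration as in 7) | COC(=O)[C@H]1[C@H](C)[C@H]2C(O[Si](C)(C)C)=C(C)[C@]1(C)C[C@@H]2C(C)=C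
F4 | step 7 | methyl 6-acetyl-1,3,6-trimethyl-5-oxo-8-[(2,2,6,6-tetramethylpiperidin-1-yl)oxy]bicyclo[2.2.2]octane-2-carboxylate, C-8 epimers | COC(=O)[C@H]1[C@H](C)[C@H]2C(=O)[C@@](C(C)=O)(C)[C@]1(C)CC2ON3C(C)(C)CCCC3(C)C
F5 | step 7 | methyl 6-acetyl-8-hydroxy-1,3,6-trimethyl-5-oxobicyclo[2.2.2]octane-2-carboxylate, C-8 epimers | COC(=O)[C@H]1[C@H](C)[C@H]2C(=O)[C@@](C(C)=O)(C)[C@]1(C)CC2O
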